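## Retrosynthetic overview

1. No ring is built: chromanone rings A/C, ring B and the (2S) centre are all bought in (2S)-liquiritigenin (1).
2. C8 and C3′ are marked as C–I bonds by double ortho-iodination of 1 with iodine (2) and iodic acid (3), giving diiodide 4.
3. The two phenols of 4 are capped with BSA (5) as the bis-TMS ether 6, which is used in the same pot without isolation.
4. Key disconnection: both aryl–CH2(prenyl) bonds, formed in one Ni-catalysed electroreductive cross-electrophile coupling of 6 with prenyl acetate (7); mild acidic work-up removes TMS and gives glabrol (8).
5. C2 is never made or broken, and no strong base is used, so the retro-oxa-Michael racemisation pathway is not opened.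

**Assumption:** natural (2S)-liquiritigenin is taken as purchasable in enantiopure form, with its ee confirmed by chiral HPLC on receipt. Catalysts, ligands, electrolytes and solvents that leave no atoms in the product are named in the conditions and not numbered.

## Route

**Step 1**
Reactants: 1, (2S)-liquiritigenin [(2S)-7-hydroxy-2-(4-hydroxyphenyl)chroman-4-one]; 2, iodine; 3, iodic acid
Product: 4, (2S)-7-hydroxy-2-(4-hydroxy-3-iodophenyl)-8-iodochroman-4-one
Conditions: I2 (0.82 equiv), HIO3 (0.41 equiv), EtOH/H2O 4:1, 0 °C → rt, dark, portionwise addition with HPLC monitoring; aq. Na2S2O3; chromatography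
Reagents that add atoms: iodine, II; iodic acid, OI(=O)=O
Why: Electrophilic aromatic iodination with base-free I2/HIO3 puts one iodine ortho to each phenolic OH and then deactivates that ring; ring A is expected to react at C8 (flanked by O7 and O1, by analogy with 2,4-dihydroxyacetophenone iodinating between its oxygens), ring B reacts at C3′ (equivalent to C5′), and the acidic medium leaves C2 untouched.

**Step 2**
Reactants: 4, (2S)-7-hydroxy-2-(4-hydroxy-3-iodophenyl)-8-iodochroman-4-one; 5, N,O-bis(trimethylsilyl)acetamide (BSA)
Product: 6, (2S)-8-iodo-2-[3-iodo-4-(trimethylsilyloxy)phenyl]-7-(trimethylsilyloxy)chroman-4-one (bis-TMS ether of 4; not isolated, solution carried directly into Step 3)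
Conditions: BSA (3 equiv), dry DMA, rt, 30 min, Ar; conversion checked by quenched-aliquot NMR; used as the crude solution
Reagents that add atoms: BSA, CC(=N[Si](C)(C)C)O[Si](C)(C)C (two Me3Si groups transferred)
Why: Neutral O-silylation of phenols by silyl transfer from BSA is fast and quantitative at room temperature, its only by-product is inert N-TMS-acetamide/acetamide, and no base touches the C3 protons, so C2 keeps its (S) configuration.

**Step 3**
Reactants: 6, bis-TMS ether from Step 2 (crude DMA solution); 7, prenyl acetate (3-methylbut-2-en-1-yl acetate)
Product: 8, glabrol [(2S)-7-hydroxy-2-[4-hydroxy-3-(3-methylbut-2-en-1-yl)phenyl]-8-(3-methylbut-2-en-1-yl)chroman-4-one]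
Conditions: NiBr2·dme (10 mol %), dtbbpy (12 mol %), prenyl acetate (4 equiv), n-Bu4NBr (0.1 M), DMA, undivided cell, Fe(+)/RVC(−), constant current, ca. 5 F mol⁻¹, cathode potential not more negative than −1.5 V vs Ag/AgCl, rt, Ar; then citric acid, MeOH/H2O, rt (cleaves both ArO–TMS); chromatography
Reagents that add atoms: prenyl acetate, CC(C)=CCOC(C)=O (two C5H9 units retained; desilylation adds only H)
Why: Proposed new method: a two-fold Ni/dtbbpy-catalysed electroreductive cross-electrophile prenylation of a transiently O-silylated bis(ortho-iodophenol), in which cathodically formed Ni(0) inserts into each Ar–I, the ArNi(II) is reduced to ArNi(I), and this ionises prenyl acetate to an ArNi(III)(η3-prenyl) species that reductively eliminates at the unsubstituted CH2 terminus to give the linear prenyl arene; the liberated acetate is scavenged as Fe(II) acetate from the sacrificial anode and any phenoxide it frees is re-silylated by the excess BSA, while the ketone, the alkenes and C2 (retained, no new stereocentre) lie outside the potential window and see no base or carbon nucleophile; the closest known reaction type is the Ni-catalysed (electro)reductive allylation of simple aryl halides with allylic acetates, which has not been shown as a double coupling on an epimerisable iodophenolic flavanone.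

## Compound list

1 | (2S)-liquiritigenin | Oc1ccc(cc1)[C@@H]2CC(=O)c3ccc(O)cc3O2 | starting material
2 | iodine | II | starting material (reagent)
3 | iodic acid | OI(=O)=O | starting material (reagent)
4 | (2S)-7-hydroxy-2-(4-hydroxy-3-iodophenyl)-8-iodochroman-4-one | Oc1ccc(cc1I)[C@@H]2CC(=O)c3ccc(O)c(I)c3O2 | intermediate
5 | N,O-bis(trimethylsilyl)acetamide (BSA) | CC(=N[Si](C)(C)C)O[Si](C)(C)C | starting material (reagent)
6 | (2S)-8-iodo-2-[3-iodo-4-(trimethylsilyloxy)phenyl]-7-(trimethylsilyloxy)chroman-4-one | C[Si](C)(C)Oc1ccc(cc1I)[C@@H]2CC(=O)c3ccc(O[Si](C)(C)C)c(I)c3O2 | intermediate
7 | prenyl acetate | CC(C)=CCOC(C)=O | starting material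
8 | glabrol, (2S) | CC(C)=CCc1cc([C@@H]2CC(=O)c3ccc(O)c(CC=C(C)C)c3O2)ccc1O | target

## Step count and risks

Total steps: 3 (Steps 2 and 3 are run in one vessel, so there are two isolations). Longest linear sequence: 3.

Three steps most likely to fail:

1. **Step 3, the proposed double electroreductive prenylation.** Likely failures are hydrodeiodination at the hindered C8 position, a branched (reverse-prenyl) isomer, or allyl transfer to the C4 ketone. Fallback (known chemistry): convert 4 to its isolated bis-TBS ether, run a Pd(0)-catalysed Stille coupling with tributyl(3-methylbut-2-en-1-yl)stannane, then remove the silyl groups with Et3N·3HF or AcOH-buffered TBAF.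

2. **Step 1, regiochemistry of the iodination.** C6 may compete with C8 on ring A, and a second iodine may enter ring A before ring B reacts. Fallback: drop the aryl-iodide marking and mark the positions through oxygen instead. Pd(0)-catalysed O-(1,1-dimethylallyl)ation of both phenols of 1, followed by aromatic Claisen rearrangement (Eu(fod)3 or about 110 °C), delivers linear prenyl to C8 and C3′ by [3,3] shift.

3. **Step 2, the transient TMS masking.** Aryl TMS ethers are labile: if they do not survive the electrolysis, free phenol can protonate the aryl–Ni intermediates, and a free 4′-phenoxide can open the C ring through a quinone methide and racemise C2. Fallback: replace transient masking with isolated, robust protecting groups (bis-TBS or bis-MOM ether of 4, coupling, then buffered fluoride or mild acid deprotection), accepting one extra isolated step.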